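- Percent of the charge is my unit, and the decision for the next run is whether to wait longer, add capture agent, or charge less substrate.

| flask | substrate | capture agent | remark | time |
|---|---|---|---|---|
| epsilon | 1.5 M | 0.10 M | run made earlier |  |
| theta | 1.5 M | 0.22 M | run made earlier |  |
| zeta | 3 M | 0.15 M | run made earlier |  |
| north-west | 1.5 M | 0.150 M |  | 80 min |
| south-east | 1.5 M | 0.150 M |  | 8.0 min |
| south-west | 1.5 M | 0.150 M |  | 25 min |

| run | time / min | substrate / % | intermediate B / % | target / % | intermediate C / % | trapped intermediate / % |
|---|---|---|---|---|---|---|
| epsilon | 0.417 | 76 | 3 | 0 | 1 | 0 |
| epsilon | 1.33 | 46 | 18 | 2 | 4 | 1 |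
| epsilon | 2.00 | 35 | 18 | 5 | 14 | 5 |
| epsilon | 3.00 | 19 | 25 | 13 | 16 | 5 |
| epsilon | 5.00 | 10 | 16 | 31 | 19 | 2 |
| theta | 1.00 | 55 | 14 | 3 | 5 | 3 |
| theta | 2.00 | 33 | 19 | 9 | 11 | 1 |
| theta | 3.00 | 22 | 23 | 16 | 15 | 3 |
| theta | 4.00 | 17 | 18 | 21 | 14 | 6 |
| theta | 5.00 | 9 | 13 | 30 | 17 | 4 |
| zeta | 0.417 | 67 | 5 | 1 | 3 | 0 |
| zeta | 0.667 | 56 | 10 | 0 | 0 | 0 |
| zeta | 1.33 | 34 | 14 | 0 | 6 | 0 |
| zeta | 2.50 | 20 | 19 | 12 | 13 | 0 |
| zeta | 5.00 | 8 | 14 | 24 | 18 | 3 |

(each reading ± 2 percentage points)

- what was read earlier has a scatter of 2 percentage points, one standard deviation
- a reading or a percentage of target counts all its forms, free or not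
- a reading of intermediate B is of its free form alone

- which of these there is most of at the end, counted by the substrate in it, north-west (intermediate B / trapped intermediate / target / intermediate C)
- which of these there is most of at the end, counted by the substrate in it, south-east (intermediate B / trapped intermediate / target / intermediate C)
- which of these there is most of at the end, counted by the substrate in it, south-west (intermediate B / trapped intermediate / target / intermediate C)
- how much there is at the end of the one of these that leads, in percent of the substrate charged: north-west
- how much there is at the end of the one of these that leads, in percent of the substrate charged: south-east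
- how much there is at the end of the one of these that leads, in percent of the substrate charged: south-west

- I add up the 5 columns at each run's last reading and take the sum from the charge. Missing are 22.0% in epsilon, 27.0% in theta and 33.0% in zeta.
- In epsilon the missing share reads 22.0% at 3.00 min and the same at 5.00 min, while intermediate B falls from 25% to 16%, so I book that share as lost, not parked.
- Substrate is the concentration to watch. At 0.417 min, zeta keeps 67% of its charge, less than the 76% of epsilon. Capture agent differs between those two runs as well, but I tentatively read a second-order path in substrate beside a first-order one.
- The ratio of those two paths should then grow with the charge. Averaging the two runs at the same charge gives a loss of 24.5%.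
- The loss odds are 0.325: the share lost over the share that goes on, a selectivity factor between the two paths.
- Zeta, with twice the charge, reads 0.493, which is 1.52 times mine. That is no clean doubling, and I hold it as a rough reading, since each sum carries the scatter of 5 readings.
- At the last reading, trapped intermediate reads 2% in epsilon and 4% in theta, with 2.20 times the capture agent. I take 3.00% for it.
- My estimate for target, once the intermediates have drained, is therefore 72.5%, for north-west and south-west alike. South-east, stopped at 8.0 min, should lie below it, and I give it no number. So I leave time and capture agent as they are and charge less substrate.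
- The forecast puts target ahead in each flask, with 88% in north-west, 56% in south-east and 89% in south-west. It reads the loss as “a reversible hidden reservoir of B”, and its north-west figure stands higher than my estimate.
- The flasks give target 74.2% in north-west, 50.6% in south-east and 74.1% in south-west. The gap between south-east and north-west is mainly the difference in time.

    substrate → intermediate A (k = 0.00720 s⁻¹)
    intermediate A ⇌ intermediate B (K = 5.60, k = 0.0440 s⁻¹)
    intermediate B → intermediate C (k = 0.00740 s⁻¹)
    intermediate A → target (k = 0.00450 s⁻¹)
    intermediate C → target (k = 0.00620 s⁻¹)
    capture agent + intermediate A → trapped intermediate (k = 0.0140 L mol⁻¹ s⁻¹)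
    2 substrate → self-condensation product (k = 0.00140 L mol⁻¹ s⁻¹)
    crystals ⇌ target, rate k8*(cs8 - [target]) while solid is left; crystals form when [target] > cs8 (solubility = 0.640 M, k = 0.270 s⁻¹)

- North-west ends with 21.2% of the charge in self-condensation product, and taking that step away lifts target from 74.2% to 94.6%, a part of the shortfall. In north-west at 800 min the product still stands at 21.2% and target at 74.2%. My estimate of 72.5% stands against 74.2% in north-west at the asked time. A neighbour of north-west, charged with 0.90 M of substrate, holds 0.600 of that charge, which scales the odds to 0.195 and my estimate to 80.7%, and that flask ends with target at 80.3%.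

The earlier runs and the new flask are calculated for an exercise, and the scatter is random.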